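(All runs were computed for substances that don't exist; noise was put on by code.)

Each unit of starting material charged ends up once: unchanged, in product, or lost to the protic impurity. So count turnovers, assuming for now that the impurity consumes starting material one for one and that each turnover takes one equivalent of solid reagent. For eta and delta, the smaller of the solid's equivalents and what the impurity leaves gives 50.0%, the turnover budget: the fraction of the charge that can become target or isomer. The solid is the limiting reagent in eta and delta, with fewer equivalents than the starting material the impurity leaves.

| setting | Saturday's | Monday's | Wednesday's | eta | delta |
|---|---|---|---|---|---|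
| starting material | 0.64 M | 0.64 M | 0.32 M | 0.64 M | 0.64 M |
| protic impurity | 0.032 M | 0.032 M | 0.032 M | 0.0320 M | 0.0320 M |
| solid reagent | 0.25 equiv | 1 equiv | 0.50 equiv | 0.500 equiv | 0.500 equiv |
| temperature | −14 °C | 0 °C | −14 °C | −20 °C | 5 °C |
| remark | run made earlier | run made earlier | run made earlier |  |  |
| time |  |  |  | 4.0 h | 4.0 h |

Saturday's run (percent of the starting material charged): time / h: target / % = 0.833: 17; 1.50: 9; 2.50: 11; 3.00: 8; 4.00: 10

Monday's run (percent of the starting material charged): time / min: target / % = 8.00: 13; 20.0: 33; 40.0: 46; 60.0: 55; 80.0: 54

Wednesday's run (percent of the starting material charged): time / h: target / % = 0.333: 18; 0.667: 20; 1.00: 20; 2.00: 23; 4.00: 19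

(scatter of a reading: 2 percentage points)

- solid, in amounts per volume of the solution: solid reagent
- at the start none of the solid reagent is in solution

- which of the two there is more of at the end, eta (target / isomer of the product)
- which of the two there is more of at the end, delta (target / isomer of the product)
- how much target is there at the end, in percent of the starting material charged: eta
- how much target is there at the end, in percent of the starting material charged: delta

Now read the share of the budget that becomes target. Saturday's budget is 25.0% and its plateau, from the second reading on, averages 9.50%. Wednesday's are 50.0% and 20.5%. Pooled, the share at −14 °C reads 40.0%. Monday's last two readings average 54.5% on a budget of 95.0%, a share of 57.4% at 0 °C. With two temperatures and this scatter I draw no line: I carry the nearest share over, 40.0% to eta and 57.4% to delta, so target comes to 20.0% and 28.7%.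

The weak link is the impurity's victim, which these readings leave open. If it destroys solid instead, the budget in eta and delta falls to 45.0% and the share at −14 °C rises to 50.0%. Monday's budget stays at 95.0%, so its share stands, and target then comes to 22.5% and 25.8%. I commit to the midpoints, 21.3% and 27.2%. On both branches the share reads higher at 0 °C than at −14 °C, and at −14 °C it reads 40.0% or 50.0%, so I call the isomer ahead in eta, which is colder, and target ahead in delta.

The forecast takes the second branch, that the “protic impurity destroys an equal amount of reagent”. It calls isomer of the product for eta and target for delta, with 21% and 27% of target. These stand close to my midpoints, but both come from the same readings, so that is no check.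

The flasks give 21.1% of target in eta, behind 28.9% of isomer, and 29.6% in delta, ahead of 20.4%.

    starting material + protic impurity → quenched substrate (k = 0.0212 /M/s, Ea = 43.0 kJ/mol)
    solid reagent ⇌ partner, rate k2*(cs2 - [partner]) while solid is left; crystals form when [partner] > cs2 (solubility = 0.0970 M, k = 0.00584 /s)
    starting material + partner → target (k = 0.00144 /M/s, Ea = 59.0 kJ/mol)
    starting material + partner → isomer of the product (k = 0.00197 /M/s, Ea = 43.0 kJ/mol)
    (constants at −20 °C)

In eta, target and isomer sum to 50.0% against the budget of 50.0%, with 5.00% as quenched substrate. The forecast's share of 47% on its budget of 45.0% and the flask's 42.2% of 50.0% land on the same target. In a further flask, like eta but with 2.00 equiv of solid, the budget becomes 95.0%, and that flask holds 39.6% of target and 54.2% of isomer, together 93.8%.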